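**Plan**

1. The central ring is a 3-methoxyphenol: the two oxygen-bearing carbons are meta with a single CH between them, and the phenol carbon is followed around the ring by the carbon carrying the 4-hydroxybenzyl group and then the carbon carrying the 3-hydroxyphenethyl group. A vinylketene and an alkoxyalkyne deliver exactly this pattern.
2. Retrosynthesis first cuts the two benzyl ether O–C bonds, then three bonds of the central ring: C(OH)–CH between the oxygens, C(OMe)–the other ring CH, and C(OH)–C(benzyl). This leads back to a dienyl diazo ketone and methoxyacetylene.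
3. The diazo ketone comes from a methyl enone (diazo transfer). The enone C=C is cut to an α-branched β-ketophosphonate and an arylacetaldehyde, and the phosphonate C–C bond to diethyl (2-oxopropyl)phosphonate and a phenethyl bromide.
4. Forward: the chain is joined by alkylation, olefination and diazo transfer. The two outer benzene rings are bought; the central ring arises in the penultimate step, and hydrogenolysis finishes the route.
5. Stereochemistry: the target has no stereocentre and is achiral, so "single enantiomer" is taken to mean the compound as drawn. The only stereo-element on the way, the enone geometry, disappears on aromatisation.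

Key step: step 9

**Route**

Step 1
Reactants: 1 2-(3-hydroxyphenyl)ethanol
Product: 2 2-[3-(benzyloxy)phenyl]ethanol
Conditions: BnBr (1.05 equiv), K2CO3, acetone, reflux
Reagents that add atoms: benzyl bromide, BrCc1ccccc1
Why: Williamson etherification in which carbonate deprotonates only the phenol (far more acidic than the primary alcohol), so benzylation should take place on the aryl oxygen alone.

Step 2
Reactants: 2 2-[3-(benzyloxy)phenyl]ethanol
Product: 3 1-(benzyloxy)-3-(2-bromoethyl)benzene
Conditions: CBr4, PPh3, CH2Cl2, 0 °C to rt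
Reagents that add atoms: carbon tetrabromide, BrC(Br)(Br)Br
Why: Appel reaction, in which the primary alcohol is activated as the alkoxyphosphonium salt and displaced by bromide (SN2) under neutral conditions that leave the benzyl ether untouched.

Step 3
Reactants: 4 diethyl (2-oxopropyl)phosphonate; 3 1-(benzyloxy)-3-(2-bromoethyl)benzene
Product: 5 diethyl {5-[3-(benzyloxy)phenyl]-2-oxopentan-3-yl}phosphonate (racemic)
Conditions: 4 (1.5 equiv), NaH, DMF, 0 °C to rt; then 3, Bu4NI (cat.), 60 °C
Reagents that add atoms: none
Why: C-alkylation of the sodium enolate of a β-ketophosphonate at the carbon between P=O and C=O with a primary bromide (malonate-type SN2); the soft, weakly basic anion and the excess of 4 should hold back E2 elimination to the styrene and double alkylation.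

Step 4
Reactants: 6 2-(4-hydroxyphenyl)ethanol
Product: 7 2-[4-(benzyloxy)phenyl]ethanol
Conditions: BnBr (1.05 equiv), K2CO3, acetone, reflux
Reagents that add atoms: benzyl bromide, BrCc1ccccc1
Why: The same phenol-selective Williamson etherification as in step 1.

Step 5
Reactants: 7 2-[4-(benzyloxy)phenyl]ethanol
Product: 8 2-[4-(benzyloxy)phenyl]acetaldehyde
Conditions: Dess–Martin periodinane, CH2Cl2, 0 °C to rt; crude aldehyde used at once
Reagents that add atoms: none
Why: Dess–Martin oxidation of a primary alcohol stops at the aldehyde under neutral, non-aqueous conditions, which suits an enolisable arylacetaldehyde that should not be stored.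

Step 6
Reactants: 5 diethyl {5-[3-(benzyloxy)phenyl]-2-oxopentan-3-yl}phosphonate; 8 2-[4-(benzyloxy)phenyl]acetaldehyde
Product: 9 (E)-5-[4-(benzyloxy)phenyl]-3-{2-[3-(benzyloxy)phenyl]ethyl}pent-3-en-2-one
Conditions: 5 (1.2 equiv), activated Ba(OH)2, THF, rt; then 8, THF/H2O 40:1, 0 °C to rt
Reagents that add atoms: none
Why: Horner–Wadsworth–Emmons olefination of an α-branched β-ketophosphonate under mild barium hydroxide conditions that tolerate base-sensitive aldehydes; the E enone (acetyl trans to the benzylic CH2) should predominate as the more stable trisubstituted alkene, and its geometry is not carried into the target.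

Step 7
Reactants: 9 (E)-5-[4-(benzyloxy)phenyl]-3-{2-[3-(benzyloxy)phenyl]ethyl}pent-3-en-2-one
Product: 11 (E)-1-diazo-5-[4-(benzyloxy)phenyl]-3-{2-[3-(benzyloxy)phenyl]ethyl}pent-3-en-2-one, via trifluoroacetyl diketone 10 (not isolated)
Conditions: LiHMDS, THF, −78 °C; CF3CO2CH2CF3, −78 °C; aq. HCl work-up; then MsN3, Et3N, H2O (1 equiv), MeCN, rt
Reagents that add atoms: methanesulfonyl azide, CS(=O)(=O)N=[N+]=[N-]; 2,2,2-trifluoroethyl trifluoroacetate, O=C(OCC(F)(F)F)C(F)(F)F (its CF3CO group stays only in intermediate 10)
Why: Detrifluoroacetylative diazo transfer (Regitz type): kinetic deprotonation of the methyl group, Claisen acylation by the trifluoroacetate, then diazo transfer with loss of the trifluoroacetyl group as its N-sulfonyl amide, the standard way to α'-diazo enones that avoids diazomethane and its cycloaddition to the enone.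

Step 8
Reactants: 12 chloroacetaldehyde dimethyl acetal
Product: 14 methoxyacetylene (methoxyethyne), via sodium methoxyacetylide 13 (not isolated)
Conditions: NaNH2 (3 equiv), liq. NH3, −33 °C; evaporate NH3; cold sat. aq. NaCl, −70 °C to rt; distil into a −78 °C trap and take up in cold ClCH2CH2Cl
Reagents that add atoms: sodium amide, [Na+].[NH2-] (sodium only in intermediate 13)
Why: Twofold base-induced elimination from an α-chloro acetal (loss of methanol and of HCl) with excess sodium amide gives the sodium acetylide of the ynol ether, which is protonated on aqueous quench; this is the standard preparation of alkoxyacetylenes.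

Step 9
Reactants: 11 (E)-1-diazo-5-[4-(benzyloxy)phenyl]-3-{2-[3-(benzyloxy)phenyl]ethyl}pent-3-en-2-one; 14 methoxyacetylene
Product: 19 2-[4-(benzyloxy)benzyl]-3-{2-[3-(benzyloxy)phenyl]ethyl}-5-methoxyphenol, via vinylketene 15 (not isolated), via methoxycyclobutenone 16 (not isolated), via dienylketene 17 (not isolated), via cyclohexadienone 18 (not isolated)
Conditions: 14 (4 equiv), hν (medium-pressure Hg lamp, Pyrex filter, λ > 300 nm), ClCH2CH2Cl, 0 °C, closed vessel; then 80 °C
Reagents that add atoms: none
Why: Irradiation above 300 nm excites only the diazo ketone; N2 is lost and the alkenyl group shifts to the former diazo carbon (photochemical Wolff rearrangement) to give vinylketene 15. The unsubstituted, nucleophilic carbon of ynol ether 14 attacks the ketene carbonyl carbon and the [2+2] cycloaddition closes to the 3-methoxy-4-alkenylcyclobutenone 16, which on warming opens by a 4π electrocyclic reaction to dienylketene 17. The six-membered ring then closes by thermal 6π (disrotatory) electrocyclisation between the ketene carbon and the alkene carbon carrying the 4-(benzyloxy)benzyl group, and dienone 18 tautomerises to the phenol; this is the photochemical variant of the Danheiser benzannulation, known for unsaturated α-diazo ketones with alkoxy- and siloxyalkynes. No stereocentre is created, since the sp3 carbons of 16 and 18 and the alkene geometry all vanish on aromatisation. The one selectivity needed is the orientation of the [2+2] step, and the polarisation of the ynol ether secures it, so that the ketene oxygen ends as the free phenol next to the benzyl-bearing carbon and the alkyne oxygen as the methyl ether, with a ring CH between them. The E alkene keeps the benzylic substituent on the outside of the closing triene, and the Pyrex cut-off keeps the benzyl aryl ethers out of the photochemistry.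

Step 10
Reactants: 19 2-[4-(benzyloxy)benzyl]-3-{2-[3-(benzyloxy)phenyl]ethyl}-5-methoxyphenol
Product: 20 2-(4-hydroxybenzyl)-3-[2-(3-hydroxyphenyl)ethyl]-5-methoxyphenol (IN1159)
Conditions: H2 (1 atm), 10% Pd/C, EtOAc/MeOH, rt
Reagents that add atoms: none
Why: Catalytic hydrogenolysis of the two benzyl aryl ethers over palladium; the diarylmethane and bibenzyl C–C bonds, the methyl ether and the arene rings are inert under these conditions.

**Compound list**

1 | 2-(3-hydroxyphenyl)ethanol | OCCc1cccc(O)c1 | starting material
2 | 2-[3-(benzyloxy)phenyl]ethanol | OCCc1cccc(OCc2ccccc2)c1 | intermediate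
3 | 1-(benzyloxy)-3-(2-bromoethyl)benzene | BrCCc1cccc(OCc2ccccc2)c1 | intermediate
4 | diethyl (2-oxopropyl)phosphonate | CC(=O)CP(=O)(OCC)OCC | starting material
5 | diethyl {5-[3-(benzyloxy)phenyl]-2-oxopentan-3-yl}phosphonate (racemic) | CCOP(=O)(OCC)C(CCc1cccc(OCc2ccccc2)c1)C(C)=O | intermediate
6 | 2-(4-hydroxyphenyl)ethanol | OCCc1ccc(O)cc1 | starting material
7 | 2-[4-(benzyloxy)phenyl]ethanol | OCCc1ccc(OCc2ccccc2)cc1 | intermediate
8 | 2-[4-(benzyloxy)phenyl]acetaldehyde | O=CCc1ccc(OCc2ccccc2)cc1 | intermediate
9 | (E)-5-[4-(benzyloxy)phenyl]-3-{2-[3-(benzyloxy)phenyl]ethyl}pent-3-en-2-one | CC(=O)/C(CCc1cccc(OCc2ccccc2)c1)=C/Cc1ccc(OCc2ccccc2)cc1 | intermediate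
10 | (E)-7-[4-(benzyloxy)phenyl]-5-{2-[3-(benzyloxy)phenyl]ethyl}-1,1,1-trifluorohept-5-ene-2,4-dione | O=C(CC(=O)/C(CCc1cccc(OCc2ccccc2)c1)=C/Cc1ccc(OCc2ccccc2)cc1)C(F)(F)F | intermediate
11 | (E)-1-diazo-5-[4-(benzyloxy)phenyl]-3-{2-[3-(benzyloxy)phenyl]ethyl}pent-3-en-2-one | [N-]=[N+]=CC(=O)/C(CCc1cccc(OCc2ccccc2)c1)=C/Cc1ccc(OCc2ccccc2)cc1 | intermediate
12 | chloroacetaldehyde dimethyl acetal (2-chloro-1,1-dimethoxyethane) | COC(CCl)OC | starting material
13 | sodium methoxyacetylide | [Na+].[C-]#COC | intermediate
14 | methoxyacetylene (methoxyethyne) | COC#C | intermediate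
15 | (E)-5-[4-(benzyloxy)phenyl]-3-{2-[3-(benzyloxy)phenyl]ethyl}penta-1,3-dien-1-one (vinylketene) | O=C=C/C(CCc1cccc(OCc2ccccc2)c1)=C/Cc1ccc(OCc2ccccc2)cc1 | intermediate
16 | 4-{(E)-1-[4-(benzyloxy)phenyl]-5-[3-(benzyloxy)phenyl]pent-2-en-3-yl}-3-methoxycyclobut-2-en-1-one (racemic) | COC1=CC(=O)C1/C(CCc1cccc(OCc2ccccc2)c1)=C/Cc1ccc(OCc2ccccc2)cc1 | intermediate
17 | (3E,5E)-7-[4-(benzyloxy)phenyl]-5-{2-[3-(benzyloxy)phenyl]ethyl}-3-methoxyhepta-1,3,5-trien-1-one (dienylketene) | O=C=C/C(OC)=C\C(CCc1cccc(OCc2ccccc2)c1)=C\Cc1ccc(OCc2ccccc2)cc1 | intermediate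
18 | 6-[4-(benzyloxy)benzyl]-5-{2-[3-(benzyloxy)phenyl]ethyl}-3-methoxycyclohexa-2,4-dien-1-one (racemic) | COC1=CC(=O)C(Cc2ccc(OCc3ccccc3)cc2)C(CCc2cccc(OCc3ccccc3)c2)=C1 | intermediate
19 | 2-[4-(benzyloxy)benzyl]-3-{2-[3-(benzyloxy)phenyl]ethyl}-5-methoxyphenol | COc1cc(O)c(Cc2ccc(OCc3ccccc3)cc2)c(CCc2cccc(OCc3ccccc3)c2)c1 | intermediate
20 | 2-(4-hydroxybenzyl)-3-[2-(3-hydroxyphenyl)ethyl]-5-methoxyphenol (IN1159) | COc1cc(O)c(Cc2ccc(O)cc2)c(CCc2cccc(O)c2)c1 | target

**Step count and risks**

Total step count: 10. Longest linear sequence: 7 steps (steps 1, 2, 3, 6, 7, 9, 10); steps 4–5 and step 8 are side branches.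

Steps most likely to fail:

Step 9. The volatile, polymerisation-prone ynol ether may be lost before it traps the vinylketene. Ketene dimerisation, acylation of the product phenol by the ketene, or secondary photoreactions would then take over. The fallback sets out from sodium methoxyacetylide 13 and diazo ketone 11 and comes back at 19. After removal of ammonia, 13 is suspended in ether and silylated with Me3SiCl to give (methoxyethynyl)trimethylsilane F1, a distillable liquid that can be weighed and stored cold. Irradiation of 11 with F1 under the same conditions should follow the same cascade with the same orientation, since silicon reinforces the ynol ether polarisation. It would place the silyl group on the ring carbon between the two oxygens, giving 2-[4-(benzyloxy)benzyl]-3-{2-[3-(benzyloxy)phenyl]ethyl}-5-methoxy-6-(trimethylsilyl)phenol F2. Protodesilylation of this electron-rich arylsilane (CF3CO2H, CH2Cl2, 0 °C) should then give 19.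

Step 7. Deprotonation at the γ-carbon, which is both allylic and benzylic, may compete with enolisation of the methyl group. The result would be double-bond migration toward the arene or acylation at the wrong site. The fallback sets out from bromide 3 and aldehyde 8 and comes back at 11; it replaces diazo transfer by acylation of diazomethane. Triethyl phosphonoacetate is alkylated with 3 (NaH, DMF) to give ethyl 4-[3-(benzyloxy)phenyl]-2-(diethoxyphosphoryl)butanoate F3. Horner–Wadsworth–Emmons reaction with 8 (NaH, THF, 0 °C) should give ethyl (E)-4-[4-(benzyloxy)phenyl]-2-{2-[3-(benzyloxy)phenyl]ethyl}but-2-enoate F4. Saponification (LiOH, THF/H2O, then HCl) gives (E)-4-[4-(benzyloxy)phenyl]-2-{2-[3-(benzyloxy)phenyl]ethyl}but-2-enoic acid F5. Oxalyl chloride with catalytic DMF gives (E)-4-[4-(benzyloxy)phenyl]-2-{2-[3-(benzyloxy)phenyl]ethyl}but-2-enoyl chloride F6, and excess diazomethane in ether at 0 °C should convert it into 11. The trisubstituted alkene is a poor dipolarophile, so pyrazoline formation should stay minor.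

Step 6. The hindered phosphonate anion may add slowly while the enolisable aldehyde self-condenses, and base may move the new double bond into conjugation with the arene. The fallback sets out from phosphonate 5 and comes back at 9; it forms the trisubstituted alkene without base and without the aldehyde. Olefination of 5 with aqueous formaldehyde and K2CO3 gives 5-[3-(benzyloxy)phenyl]-3-methylidenepentan-2-one F7. Commercial 4-allylphenol is benzylated (BnBr, K2CO3, acetone) to 1-(benzyloxy)-4-(prop-2-en-1-yl)benzene F8. Cross-metathesis of F7 with F8 (Hoveyda–Grubbs second-generation catalyst, CH2Cl2, 40 °C, benzoquinone to suppress allyl isomerisation) should then give enone 9, mainly as the E isomer.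

Further compounds

F1 | step 9 | (methoxyethynyl)trimethylsilane | COC#C[Si](C)(C)C
F2 | step 9 | 2-[4-(benzyloxy)benzyl]-3-{2-[3-(benzyloxy)phenyl]ethyl}-5-methoxy-6-(trimethylsilyl)phenol | COc1cc(CCc2cccc(OCc3ccccc3)c2)c(Cc2ccc(OCc3ccccc3)cc2)c(O)c1[Si](C)(C)C
F3 | step 7 | ethyl 4-[3-(benzyloxy)phenyl]-2-(diethoxyphosphoryl)butanoate (racemic) | CCOC(=O)C(CCc1cccc(OCc2ccccc2)c1)P(=O)(OCC)OCC
F4 | step 7 | ethyl (E)-4-[4-(benzyloxy)phenyl]-2-{2-[3-(benzyloxy)phenyl]ethyl}but-2-enoate | CCOC(=O)/C(CCc1cccc(OCc2ccccc2)c1)=C/Cc1ccc(OCc2ccccc2)cc1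
F5 | step 7 | (E)-4-[4-(benzyloxy)phenyl]-2-{2-[3-(benzyloxy)phenyl]ethyl}but-2-enoic acid | OC(=O)/C(CCc1cccc(OCc2ccccc2)c1)=C/Cc1ccc(OCc2ccccc2)cc1
F6 | step 7 | (E)-4-[4-(benzyloxy)phenyl]-2-{2-[3-(benzyloxy)phenyl]ethyl}but-2-enoyl chloride | ClC(=O)/C(CCc1cccc(OCc2ccccc2)c1)=C/Cc1ccc(OCc2ccccc2)cc1
F7 | step 6 | 5-[3-(benzyloxy)phenyl]-3-methylidenepentan-2-one | CC(=O)C(=C)CCc1cccc(OCc2ccccc2)c1
F8 | step 6 | 1-(benzyloxy)-4-(prop-2-en-1-yl)benzene | C=CCc1ccc(OCc2ccccc2)cc1
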